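Early in the ochre run, at 1.33 min, the readings stand at 7% target against 57% side product, a target-to-side-product ratio of 0.123. From 5.00 min in the ochre run the ratio is flat at 0.218, and from 8.00 min in the red run at 0.231, although [starting material] differs, 0.0025 M against 0.010 M, at equal [coupling partner]. Pooled, this plateau (a selectivity factor, target over side product) reads 0.226, so the flask at 0.0050 M may borrow these readings.

| flask | starting material | coupling partner | remark | time |
|---|---|---|---|---|
| ochre | 0.0025 M | 0.020 M | run made earlier |  |
| red | 0.010 M | 0.020 M | run made earlier |  |
| flask | 0.0050 M | 0.0200 M |  | 30 min |

| run | time / min | side product / % | target / % |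
|---|---|---|---|
| ochre | 1.33 | 57 | 7 |
| ochre | 2.50 | 73 | 16 |
| ochre | 5.00 | 80 | 18 |
| ochre | 10.0 | 82 | 18 |
| ochre | 20.0 | 81 | 17 |
| red | 4.00 | 76 | 16 |
| red | 8.00 | 83 | 18 |
| red | 10.0 | 82 | 20 |
| red | 15.0 | 82 | 17 |
| red | 20.0 | 82 | 21 |

(readings scatter by 1.5 percentage points)

- share of side product in side product plus target at 4.0 s
- share of side product in side product plus target at 80 s
- share of side product in side product plus target at 30 min
- which of side product and target there is more of at 30 min

Two extreme flasks can be solved in the head. If target formed in step with side product, the share of side product would be 81.6% at every time. If target formed behind a delay, the share would start at 100 % and fall to that plateau. The ochre ratio lies between, above zero yet below the plateau. The reckoning here therefore treats target as a correction and lets the ratio climb exponentially, which puts the time constant at 1.69 min. This time constant of the climb, the target lag, rests on one reading with a scatter of 1.5 percentage points.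

For the flask at 4.0 s, far shorter than the lag, this reckoning makes the ratio the plateau times time over lag, a correction of 0.889%, so its share is 99.1%. At 80 s the reckoning takes over the ochre reading for the flask, 89.0%. At 30 min, far beyond the lag, the reckoned share is the plateau's 81.6%, with side product ahead.

The forecast gives 93%, 87% and 82%, with side product ahead. It reads the same early point, “This hints that target lags”, but its two early shares differ from those reckoned here.

The flask gives 98.1%, 85.7% and 82.0%, with side product ahead.

    intermediate A ⇌ intermediate B (K = 0.590, k = 0.0300 /s)
    starting material ⇌ intermediate A (K = 1.10, k = 0.0510 /s)
    coupling partner + intermediate B → target (k = 1.10 /M/s)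
    coupling partner + intermediate B ⇌ intermediate C (K = 38.0 /M, k = 3.10 /M/s)
    coupling partner + intermediate A → side product (k = 2.10 /M/s)

Put through the same definition, the flask's shares at 80 s and 30 min give a plateau ratio of 0.219 and a target lag of 0.929 min, beside the 1.69 min from the single scattered ochre reading. The neighbouring flask, with [coupling partner] at 0.080 M, gives shares of 91.7% and 89.7% at those times. Its plateau ratio is thus 0.115, half the flask's, and its target lag is 0.856 min. Target ends in that neighbouring flask at 10.3% of the starting material charged.

The earlier runs and the new flask are simulated with made-up constants; noise was put on by code.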